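## Retrosynthetic overview

1. Target 17 ⇐ removal of the C4 silyl ether from 16.
2. 16 ⇐ α-ketol ring expansion of acylcyclopentenol 15: the ring CH2 shifts from the carbinol carbon to the acyl carbon. This is the only ring-forming event (bought cyclopentene → cyclohexenone) and it relays the carbinol configuration to C6.
3. 15 ⇐ boron aldol of methyl ketone 12 with (9Z)-hexadec-9-enal 6 (C1'–C2' bond, C2' stereocentre).
4. 12 ⇐ (4S)-4-hydroxycyclopent-2-enone 7 (silylated) + 1-ethoxyvinyllithium, added anti to the silyloxy group.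
5. 6 ⇐ oct-1-yne 1 + 7-bromohept-1-ene 2: alkylation, Z-semi-hydrogenation, linear hydroformylation.

Assumption: oct-1-yne, 7-bromohept-1-ene, ethyl vinyl ether and (4S)-4-hydroxycyclopent-2-en-1-one (single enantiomer) are taken as catalogue chemicals.

## Route

Step 1
Reactants: 1 oct-1-yne; 2 7-bromohept-1-ene
Product: 4 pentadec-1-en-8-yne, via lithium oct-1-yn-1-ide 3 (not isolated)
Conditions: n-BuLi, THF, −78 → 0 °C; then 2, DMPU, 0 °C → rt
Reagents that add atoms: none
Why: SN2 alkylation of a lithium acetylide by a primary bromide (acetylide alkylation); the remote terminal alkene is inert.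

Step 2
Reactants: 4 pentadec-1-en-8-yne
Product: 5 (8Z)-pentadeca-1,8-diene
Conditions: H2 (1 atm), Lindlar Pd, quinoline, hexane, rt, stopped at 1.0 equiv H2
Reagents that add atoms: none
Why: Lindlar semi-hydrogenation delivers H2 syn on poisoned Pd to give the Z-alkene, and the alkyne is adsorbed much more strongly than the monosubstituted alkene, which survives when uptake is stopped at one equivalent.

Step 3
Reactants: 5 (8Z)-pentadeca-1,8-diene
Product: 6 (9Z)-hexadec-9-enal
Conditions: Rh(acac)(CO)2 (0.5 mol %), Xantphos (2 mol %), CO/H2 1:1 (10 bar), toluene, 70 °C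
Reagents that add atoms: carbon monoxide, [C-]#[O+]
Why: Rh/wide-bite-angle-bisphosphine hydroformylation places CHO on the terminal carbon of the monosubstituted alkene only; the 1,2-disubstituted Z-alkene neither reacts nor isomerises under these mild conditions.

Step 4
Reactants: 7 (4S)-4-hydroxycyclopent-2-en-1-one
Product: 8 (4S)-4-{[tert-butyl(dimethyl)silyl]oxy}cyclopent-2-en-1-one
Conditions: TBSCl, imidazole, CH2Cl2, 0 °C → rt
Reagents that add atoms: tert-butyldimethylsilyl chloride (TBSCl), CC(C)(C)[Si](C)(C)Cl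
Why: Imidazole-promoted silylation of the secondary alcohol; the C4 stereocentre is untouched.

Step 5
Reactants: 8 (4S)-4-{[tert-butyl(dimethyl)silyl]oxy}cyclopent-2-en-1-one; 9 ethyl vinyl ether
Product: 12 1-[(1R,4S)-4-{[tert-butyl(dimethyl)silyl]oxy}-1-hydroxycyclopent-2-en-1-yl]ethan-1-one, via 1-ethoxyvinyllithium 10 (not isolated), via enol ether carbinol 11 (not isolated)
Conditions: 9, t-BuLi, THF, −78 → 0 °C; then 8, −78 °C; then 0.5 M aq. HCl, 0 °C
Reagents that add atoms: water, O
Why: 1,2-Addition of an α-lithiated enol ether (acetyl-anion equivalent) to the enone anti to the bulky C4 silyloxy group sets the tertiary carbinol as 1R (OH cis to OTBS), and dilute-acid enol-ether hydrolysis unveils the methyl ketone; the minor syn adduct is removed by chromatography.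

Step 6
Reactants: 12 1-[(1R,4S)-4-{[tert-butyl(dimethyl)silyl]oxy}-1-hydroxycyclopent-2-en-1-yl]ethan-1-one; 6 (9Z)-hexadec-9-enal
Product: 15 (3S,11Z)-1-[(1R,4S)-4-{[tert-butyl(dimethyl)silyl]oxy}-1-hydroxycyclopent-2-en-1-yl]-3-hydroxyoctadec-11-en-1-one, via boron enolate 13 (not isolated), via boron aldolate 14 (not isolated)
Conditions: Ipc2BCl (2.2 equiv; its enantiomer chosen for the 3S aldol), Et3N (2.6 equiv), Et2O, 0 °C; 6, −78 → −20 °C; then MeOH, pH 7 buffer, 30% H2O2, 0 °C
Reagents that add atoms: none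
Why: Paterson boron aldol of a methyl ketone, in which the first equivalent of chloroborane caps the tertiary OH and the Ipc ligands (from α-pinene) direct the enol borinate to the Re face of the aldehyde to set 3S; selectivity is expected to be moderate and the 3R diastereomer is removed by chromatography.

Step 7
Reactants: 15 (3S,11Z)-1-[(1R,4S)-4-{[tert-butyl(dimethyl)silyl]oxy}-1-hydroxycyclopent-2-en-1-yl]-3-hydroxyoctadec-11-en-1-one
Product: 16 (4S,6R)-4-{[tert-butyl(dimethyl)silyl]oxy}-6-hydroxy-6-[(2S,10Z)-2-hydroxyheptadec-10-en-1-yl]cyclohex-2-en-1-one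
Conditions: Sc(OTf)3 (10 mol %), 2,6-di-tert-butyl-4-methylpyridine (20 mol %), 4 Å MS, MeCN, 40 °C
Reagents that add atoms: none
Why: Proposed new method: Sc(III)-catalysed, chelation-locked α-ketol (acyloin) ring expansion of an unprotected 1-(β-hydroxyacyl)cyclopent-2-en-1-ol. The tertiary alkoxide and the ketone oxygen bind Sc in a five-membered chelate (the C3 hydroxyl as a third donor), which holds O–C–C=O syn-periplanar and activates the ketone; the ring C1–C5 σ-bond, perpendicular to the carbonyl plane, then shifts suprafacially to the acyl carbon, which becomes the tertiary carbinol C6 while old C1 becomes the enone carbonyl. The shift is stereospecific, so the 1R carbinol configuration is transferred to 6R (OH cis to the 4-silyloxy group). All syn shifts are reversible and lead to the same C6 epimer, so the non-conjugated isomer from competing migration of the vinylic C2 drains into the conjugated cyclohexenone, the thermodynamic sink (cyclopentene strain released, enone conjugation gained). Closest known reaction type: Lewis-acid- or metal-alkoxide-mediated α-ketol ring expansion of saturated 1-acylcycloalkanols (steroid D-homoannulation), to my knowledge not shown for 1-acylcyclopent-2-enols or with a free aldol hydroxyl.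

Step 8
Reactants: 16 (4S,6R)-4-{[tert-butyl(dimethyl)silyl]oxy}-6-hydroxy-6-[(2S,10Z)-2-hydroxyheptadec-10-en-1-yl]cyclohex-2-en-1-one
Product: 17 (4S,6R)-4,6-dihydroxy-6-[(2S,10Z)-2-hydroxyheptadec-10-en-1-yl]cyclohex-2-en-1-one
Conditions: HF·pyridine, pyridine, THF, 0 °C → rt
Reagents that add atoms: none
Why: Fluoride-driven desilylation (Si–F bond formation) under buffered conditions that do not provoke retro-aldol or dehydration; no stereocentre is touched.

## Compound list

1 | oct-1-yne | CCCCCCC#C | starting material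
2 | 7-bromohept-1-ene | C=CCCCCCBr | starting material
3 | lithium oct-1-yn-1-ide | [Li]C#CCCCCCC | intermediate
4 | pentadec-1-en-8-yne | C=CCCCCCC#CCCCCCC | intermediate
5 | (8Z)-pentadeca-1,8-diene | C=CCCCCC/C=C\CCCCCC | intermediate
6 | (9Z)-hexadec-9-enal | O=CCCCCCCC/C=C\CCCCCC | intermediate
7 | (4S)-4-hydroxycyclopent-2-en-1-one | O=C1C[C@H](O)C=C1 | starting material
8 | (4S)-4-{[tert-butyl(dimethyl)silyl]oxy}cyclopent-2-en-1-one | O=C1C[C@H](O[Si](C)(C)C(C)(C)C)C=C1 | intermediate
9 | ethyl vinyl ether (ethoxyethene) | C=COCC | starting material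
10 | 1-ethoxyvinyllithium | [Li]C(=C)OCC | intermediate
11 | enol ether carbinol: (1R,4S)-4-{[tert-butyl(dimethyl)silyl]oxy}-1-(1-ethoxyethenyl)cyclopent-2-en-1-ol | CCOC(=C)[C@@]1(O)C[C@H](O[Si](C)(C)C(C)(C)C)C=C1 | intermediate
12 | 1-[(1R,4S)-4-{[tert-butyl(dimethyl)silyl]oxy}-1-hydroxycyclopent-2-en-1-yl]ethan-1-one | CC(=O)[C@@]1(O)C[C@H](O[Si](C)(C)C(C)(C)C)C=C1 | intermediate
13 | boron enolate: enol diisopinocampheylborinate of 12 with the tertiary O also bound to B(Ipc)2, Ipc = isopinocampheyl from one enantiomer of α-pinene (Ipc stereocentres left unspecified in the SMILES of 13 and 14) | C=C(OB(C3CC4CC(C3C)C4(C)C)C3CC4CC(C3C)C4(C)C)[C@@]1(OB(C3CC4CC(C3C)C4(C)C)C3CC4CC(C3C)C4(C)C)C[C@H](O[Si](C)(C)C(C)(C)C)C=C1 | intermediate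
14 | boron aldolate: 15 with the C3 oxygen and the ring C1 oxygen each bound to B(Ipc)2 | CCCCCC/C=C\CCCCCCC[C@H](OB(C3CC4CC(C3C)C4(C)C)C3CC4CC(C3C)C4(C)C)CC(=O)[C@@]1(OB(C3CC4CC(C3C)C4(C)C)C3CC4CC(C3C)C4(C)C)C[C@H](O[Si](C)(C)C(C)(C)C)C=C1 | intermediate
15 | (3S,11Z)-1-[(1R,4S)-4-{[tert-butyl(dimethyl)silyl]oxy}-1-hydroxycyclopent-2-en-1-yl]-3-hydroxyoctadec-11-en-1-one | CCCCCC/C=C\CCCCCCC[C@H](O)CC(=O)[C@@]1(O)C[C@H](O[Si](C)(C)C(C)(C)C)C=C1 | intermediate
16 | (4S,6R)-4-{[tert-butyl(dimethyl)silyl]oxy}-6-hydroxy-6-[(2S,10Z)-2-hydroxyheptadec-10-en-1-yl]cyclohex-2-en-1-one | CCCCCC/C=C\CCCCCCC[C@H](O)C[C@@]1(O)C[C@H](O[Si](C)(C)C(C)(C)C)C=CC1=O | intermediate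
17 | (4S,6R)-4,6-dihydroxy-6-[(2S,10Z)-2-hydroxyheptadec-10-en-1-yl]cyclohex-2-en-1-one | CCCCCC/C=C\CCCCCCC[C@H](O)C[C@@]1(O)C[C@H](O)C=CC1=O | target

## Step count and risks

Total step count: 8. Longest linear sequence: 6 (steps 1, 2, 3, 6, 7, 8).

The three steps most likely to fail:

**Step 7 (the proposed new ring expansion).** Risks: retro-aldol or dehydration of the free aldol under the Lewis acid, leakage through a non-chelated (anti) pathway that would give the C6 epimer, or stalling at the non-conjugated ketol isomer. The fallback uses known chemistry, sets out from 15 and comes back at 17. The secondary C3 hydroxyl alone is silylated (TESOTf, 2,6-lutidine, CH2Cl2, −78 °C; the tertiary ketol OH is too hindered) to give (3S,11Z)-1-[(1R,4S)-4-{[tert-butyl(dimethyl)silyl]oxy}-1-hydroxycyclopent-2-en-1-yl]-3-(triethylsilyloxy)octadec-11-en-1-one F1, in which the retro-aldol and dehydration channels are closed. F1 is then put through the classical stoichiometric aluminium-alkoxide acyloin ring expansion (Al(Ot-Bu)3, toluene, 80 °C, the D-homoannulation protocol); the aluminium alkoxide of the tertiary OH chelates the ketone, so the same syn course applies. This gives (4S,6R)-4-{[tert-butyl(dimethyl)silyl]oxy}-6-hydroxy-6-[(2S,10Z)-2-(triethylsilyloxy)heptadec-10-en-1-yl]cyclohex-2-en-1-one F2. HF·pyridine then removes both silyl groups and gives 17 directly.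

**Step 6 (boron aldol).** Risks: only moderate reagent control from the Ipc ligands (the sense of induction of the chosen Ipc2BCl enantiomer should be confirmed on a model), and interference by the free tertiary hydroxyl. The fallback sets out from 12 and comes back at 15. 12 is silylated twice (TMSOTf, Et3N, CH2Cl2, 0 °C) to give tert-butyl(dimethyl){[(1S,4R)-4-(trimethylsilyloxy)-4-[1-(trimethylsilyloxy)ethenyl]cyclopent-2-en-1-yl]oxy}silane F3. F3 is used in a chiral-Lewis-acid-catalysed Mukaiyama aldol with 6 (tryptophan-derived B-butyl oxazaborolidinone, 20 mol %, EtCN, −78 °C); the transition state is open and the face is set by the catalyst antipode, chosen for Re-face attack, not by a ligand on the enolate. This gives (3S,11Z)-1-[(1R,4S)-4-{[tert-butyl(dimethyl)silyl]oxy}-1-(trimethylsilyloxy)cyclopent-2-en-1-yl]-3-(trimethylsilyloxy)octadec-11-en-1-one F4. Citric acid in MeOH removes both trimethylsilyl groups and gives 15.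

**Step 2 (semi-hydrogenation beside a terminal alkene).** Risks: partial hydrogenation of the vinyl group or Z/E erosion, giving inseparable hydrocarbons. The fallback sets out from 1 and comes back at 6, with no terminal alkene ever present. 1 is alkylated (n-BuLi; 1-bromo-6-chlorohexane, THF/DMPU) to 1-chlorotetradec-7-yne F5. Magnesium in THF converts F5 into tetradec-7-yn-1-ylmagnesium chloride F6, which opens ethylene oxide (CuI cat., −30 °C) to give hexadec-9-yn-1-ol F7. Lindlar semi-hydrogenation gives (9Z)-hexadec-9-en-1-ol F8, and Dess–Martin oxidation gives 6.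

## Further compounds

F1 | step 7 | (3S,11Z)-1-[(1R,4S)-4-{[tert-butyl(dimethyl)silyl]oxy}-1-hydroxycyclopent-2-en-1-yl]-3-(triethylsilyloxy)octadec-11-en-1-one | CCCCCC/C=C\CCCCCCC[C@H](O[Si](CC)(CC)CC)CC(=O)[C@@]1(O)C[C@H](O[Si](C)(C)C(C)(C)C)C=C1
F2 | step 7 | (4S,6R)-4-{[tert-butyl(dimethyl)silyl]oxy}-6-hydroxy-6-[(2S,10Z)-2-(triethylsilyloxy)heptadec-10-en-1-yl]cyclohex-2-en-1-one | CCCCCC/C=C\CCCCCCC[C@H](O[Si](CC)(CC)CC)C[C@@]1(O)C[C@H](O[Si](C)(C)C(C)(C)C)C=CC1=O
F3 | step 6 | tert-butyl(dimethyl){[(1S,4R)-4-(trimethylsilyloxy)-4-[1-(trimethylsilyloxy)ethenyl]cyclopent-2-en-1-yl]oxy}silane | C=C(O[Si](C)(C)C)[C@@]1(O[Si](C)(C)C)C[C@H](O[Si](C)(C)C(C)(C)C)C=C1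
F4 | step 6 | (3S,11Z)-1-[(1R,4S)-4-{[tert-butyl(dimethyl)silyl]oxy}-1-(trimethylsilyloxy)cyclopent-2-en-1-yl]-3-(trimethylsilyloxy)octadec-11-en-1-one | CCCCCC/C=C\CCCCCCC[C@H](O[Si](C)(C)C)CC(=O)[C@@]1(O[Si](C)(C)C)C[C@H](O[Si](C)(C)C(C)(C)C)C=C1
F5 | step 2 | 1-chlorotetradec-7-yne | ClCCCCCCC#CCCCCCC
F6 | step 2 | tetradec-7-yn-1-ylmagnesium chloride | Cl[Mg]CCCCCCC#CCCCCCC
F7 | step 2 | hexadec-9-yn-1-ol | OCCCCCCCCC#CCCCCCC
F8 | step 2 | (9Z)-hexadec-9-en-1-ol | OCCCCCCCC/C=C\CCCCCC
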